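The 2,2-dimethyldihydropyran fused to the chromone A ring (ring O on C5, CH2 on C6) is disconnected as the [4+2] adduct of isobutene and the ortho-quinone methide O=C5–C6=CH2. The cycloaddition is run early, on a phloroacetophenone Mannich base whose other flanking oxygen (later O7) is MOM-blocked: heating expels dimethylamine and isobutene adds, forming the ArCH2–CH2 and ArO–CMe2 bonds in one operation. The new ring also ties up one ortho oxygen, so the later pyranone closure must use the other, which fixes prenyl at C8. The benzofuran half then comes from a Nenitzescu-type annulation of the derived 2-morpholinochromone with a chroman-5,8-quinone.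

Key step: step 4

Remark: the target has no stereocentre and no stereogenic double bond, so no configuration has to be set. Locants follow chromone numbering (O1, C2–C8a; B ring C1'–C6'; the furan oxygen joins C2 and C2'). Isobutene and 2,5-dimethoxyphenol are taken as catalogue chemicals.

Step 1
Reactants: 1 2,4,6-trihydroxyacetophenone; 2 prenyl bromide (1-bromo-3-methylbut-2-ene)
Product: 3 1-[2,4,6-trihydroxy-3-(3-methylbut-2-en-1-yl)phenyl]ethan-1-one
Conditions: DBU, THF, 0 °C → rt
Reagents that add atoms: none
Why: Base-mediated C-alkylation of the phloroglucinol-type phenoxide with the allylic bromide (direct C-prenylation of an acylphloroglucinol); the two free ring carbons are equivalent, so a single mono-C-prenyl isomer should result.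

Step 2
Reactants: 3 C-prenyl phloroacetophenone
Product: 4 1-[2,6-dihydroxy-4-(methoxymethoxy)-3-(3-methylbut-2-en-1-yl)phenyl]ethan-1-one
Conditions: MOMCl (1.05 equiv), i-Pr2NEt, CH2Cl2, 0 °C
Reagents that add atoms: chloromethyl methyl ether (MOMCl), COCCl
Why: Williamson-type O-alkylation (MOM ether formation): the para-OH is the most acidic phenol and the only one not tied to the acetyl carbonyl by a hydrogen bond, so one equivalent of MOMCl should react there.

Step 3
Reactants: 4 para-MOM ether
Product: 5 1-[3-[(dimethylamino)methyl]-2,6-dihydroxy-4-(methoxymethoxy)-5-(3-methylbut-2-en-1-yl)phenyl]ethan-1-one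
Conditions: 37% aq. CH2O, 40% aq. Me2NH, EtOH, rt
Reagents that add atoms: formaldehyde, C=O; dimethylamine, CNC
Why: Phenolic Mannich reaction: the iminium ion attacks the only unsubstituted ring carbon, which lies between a free OH and the MOM ether and is activated by three oxygens.

Step 4
Reactants: 5 phenolic Mannich base; 6 isobutene (2-methylpropene)
Product: 8 1-[7-hydroxy-5-(methoxymethoxy)-2,2-dimethyl-6-(3-methylbut-2-en-1-yl)-3,4-dihydro-2H-chromen-8-yl]ethan-1-one, via ortho-quinone methide 7 (not isolated)
Conditions: isobutene (30 equiv, condensed in), PhMe (0.02 M), sealed steel tube, 150 °C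
Reagents that add atoms: none
Why: Thermal β-elimination of dimethylamine from the hydrogen-bonded phenolic Mannich base gives ortho-quinone methide 7, an electron-poor 1-oxadiene that is captured by isobutene in an inverse-electron-demand hetero-Diels–Alder reaction. This is the standard chroman synthesis from ortho-quinone methides and alkenes, the same reaction type that joins acylphloroglucinol quinone methides to 1,1-disubstituted terpene alkenes. The dihydropyran ring is closed by this intermolecular, concerted but asynchronous [4+2] cycloaddition (C–C bond to the exocyclic methylene leading, O–C bond following), and rearomatisation makes it irreversible. The unsubstituted CH2 terminus of isobutene bonds to the electrophilic methylene and the tertiary carbon, which carries the developing positive charge, bonds to oxygen, giving the 2,2-dimethyl pattern; no stereocentre is formed. The step needs ring closure on the oxygen ortho to the acetyl group and not on the para oxygen, and the MOM ether secures this because only one free hydroxyl flanks the CH2NMe2 carbon. The large excess of isobutene at low substrate concentration should outrun capture of 7 by the trisubstituted prenyl alkene or by a second molecule of 7.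

Step 5
Reactants: 8 chroman methyl ketone
Product: 9 1-[7-hydroxy-5-(methoxymethoxy)-2,2-dimethyl-6-(3-methylbut-2-en-1-yl)-3,4-dihydro-2H-chromen-8-yl]-3,3-bis(methylsulfanyl)prop-2-en-1-one
Conditions: t-BuOK (3.3 equiv), CS2, THF, 0 °C; then MeI (2.1 equiv), 0 °C → rt
Reagents that add atoms: carbon disulfide, S=C=S; iodomethane, CI
Why: α-Oxo ketene dithioacetal synthesis: the methyl ketone enolate adds to CS2 and the ene-1,1-dithiolate is S-methylated twice, the thiolates being far more nucleophilic than the chelated, hindered phenoxide, which should stay free.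

Step 6
Reactants: 9 ketene dithioacetal
Product: 11 7-(methoxymethoxy)-2-(morpholin-4-yl)-8-(3-methylbut-2-en-1-yl)chromen-4-one bearing a 2,2-dimethyl-3,4-dihydro-2H-pyran ring fused at C5–C6 (ring O on C5; CH2 on C6), via ketene N,S-acetal 10 (not isolated)
Conditions: morpholine (3 equiv), EtOH, reflux
Reagents that add atoms: morpholine, C1COCCN1
Why: Vinylic addition–elimination: morpholine displaces one methylthio group to give the ketene N,S-acetal and the ortho-phenol displaces the second in a 6-endo-trig addition–elimination, the known route from o-hydroxyaryl ketene dithioacetals to 2-aminochromones; the only free phenol is the one next to the prenyl group, which places prenyl at C8.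

Step 7
Reactants: 12 2,5-dimethoxyphenol
Product: 13 2-[(dimethylamino)methyl]-3,6-dimethoxyphenol
Conditions: 37% aq. CH2O, 40% aq. Me2NH, EtOH, rt → 50 °C
Reagents that add atoms: formaldehyde, C=O; dimethylamine, CNC
Why: Phenolic Mannich reaction, delivered through the hydrogen bond between the phenol and the aminomethylating agent to the one free ortho carbon (between OH and OMe).

Step 8
Reactants: 13 Mannich base; 6 isobutene
Product: 15 5,8-dimethoxy-2,2-dimethyl-3,4-dihydro-2H-chromene, via ortho-quinone methide 14 (not isolated)
Conditions: isobutene (excess), PhMe, sealed steel tube, 180 °C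
Reagents that add atoms: none
Why: Same reaction type as step 4: thermal deamination to ortho-quinone methide 14 and hetero-Diels–Alder capture by isobutene, with the tertiary carbon bonding to oxygen.

Step 9
Reactants: 15 dimethoxychroman
Product: 16 2,2-dimethyl-3,4-dihydro-2H-chromene-5,8-dione
Conditions: (NH4)2Ce(NO3)6 (2.5 equiv), MeCN/H2O, 0 °C
Reagents that add atoms: water, O
Why: Oxidative demethylation of a para-dimethoxyarene to the para-quinone with cerium(IV) ammonium nitrate; water attacks the arene radical cation at the two methoxy-bearing carbons and supplies both carbonyl oxygens.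

Step 10
Reactants: 11 2-morpholinochromone; 16 chroman-5,8-quinone
Product: 18 7-O-methoxymethyl ether of the target coumaronochromone, via hydroquinone adduct 17 (not isolated)
Conditions: 16 (1.1 equiv), AcOH, rt → 40 °C
Reagents that add atoms: none
Why: Nenitzescu-type benzofuran annulation of a tertiary enaminone with a 1,4-benzoquinone: nucleophilic C3 of the aminochromone adds to C6 of 16 (β to the C8 carbonyl, the more electrophilic one because the ring oxygen deactivates the C5 carbonyl as a vinylogous ester), the hydroquinone OH next to the new C–C bond attacks the amine-bearing C2, and loss of morpholine aromatises the furan, so the reaction is redox-neutral and the amine marks the carbon that receives the furan oxygen.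

Step 11
Reactants: 18 MOM-protected coumaronochromone
Product: 19 target compound CNP0081329.0
Conditions: 3 M HCl, MeOH, rt
Reagents that add atoms: none
Why: Acid-catalysed methanolysis of the MOM acetal (transacetalisation to dimethoxymethane) under conditions mild enough to leave the ortho-prenyl phenol and both chroman rings untouched.

Compound list
1 | 2,4,6-trihydroxyacetophenone | CC(=O)c1c(O)cc(O)cc1O | starting material
2 | prenyl bromide (1-bromo-3-methylbut-2-ene) | CC(C)=CCBr | starting material
3 | 1-[2,4,6-trihydroxy-3-(3-methylbut-2-en-1-yl)phenyl]ethan-1-one | CC(=O)c1c(O)cc(O)c(CC=C(C)C)c1O | intermediate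
4 | 1-[2,6-dihydroxy-4-(methoxymethoxy)-3-(3-methylbut-2-en-1-yl)phenyl]ethan-1-one | CC(=O)c1c(O)cc(OCOC)c(CC=C(C)C)c1O | intermediate
5 | 1-[3-[(dimethylamino)methyl]-2,6-dihydroxy-4-(methoxymethoxy)-5-(3-methylbut-2-en-1-yl)phenyl]ethan-1-one | CC(=O)c1c(O)c(CN(C)C)c(OCOC)c(CC=C(C)C)c1O | intermediate
6 | isobutene (2-methylpropene) | CC(C)=C | starting material
7 | ortho-quinone methide, formed in the flask and not isolated: 2-acetyl-3-hydroxy-5-(methoxymethoxy)-6-methylidene-4-(3-methylbut-2-en-1-yl)cyclohexa-2,4-dien-1-one | CC(=O)C1=C(O)C(CC=C(C)C)=C(OCOC)C(=C)C1=O | intermediate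
8 | 1-[7-hydroxy-5-(methoxymethoxy)-2,2-dimethyl-6-(3-methylbut-2-en-1-yl)-3,4-dihydro-2H-chromen-8-yl]ethan-1-one | CC(=O)c1c(O)c(CC=C(C)C)c(OCOC)c2CCC(C)(C)Oc12 | intermediate
9 | 1-[7-hydroxy-5-(methoxymethoxy)-2,2-dimethyl-6-(3-methylbut-2-en-1-yl)-3,4-dihydro-2H-chromen-8-yl]-3,3-bis(methylsulfanyl)prop-2-en-1-one | CSC(SC)=CC(=O)c1c(O)c(CC=C(C)C)c(OCOC)c2CCC(C)(C)Oc12 | intermediate
10 | ketene N,S-acetal, formed in the flask and not isolated (drawn as the Z isomer; push–pull alkene, E/Z interconvert readily): (Z)-1-[7-hydroxy-5-(methoxymethoxy)-2,2-dimethyl-6-(3-methylbut-2-en-1-yl)-3,4-dihydro-2H-chromen-8-yl]-3-(methylsulfanyl)-3-(morpholin-4-yl)prop-2-en-1-one | CS/C(=C\C(=O)c1c(O)c(CC=C(C)C)c(OCOC)c2CCC(C)(C)Oc12)N1CCOCC1 | intermediate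
11 | 7-(methoxymethoxy)-2-(morpholin-4-yl)-8-(3-methylbut-2-en-1-yl)chromen-4-one with a 2,2-dimethyl-3,4-dihydro-2H-pyran ring fused at C5–C6 (ring O on C5, CH2 on C6) | O=c1cc(N2CCOCC2)oc2c(CC=C(C)C)c(OCOC)c3CCC(C)(C)Oc3c12 | intermediate
12 | 2,5-dimethoxyphenol | COc1ccc(OC)c(O)c1 | starting material
13 | 2-[(dimethylamino)methyl]-3,6-dimethoxyphenol | COc1ccc(OC)c(O)c1CN(C)C | intermediate
14 | ortho-quinone methide, formed in the flask and not isolated: 2,5-dimethoxy-6-methylidenecyclohexa-2,4-dien-1-one | C=C1C(=O)C(OC)=CC=C1OC | intermediate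
15 | 5,8-dimethoxy-2,2-dimethyl-3,4-dihydro-2H-chromene | COc1ccc(OC)c2OC(C)(C)CCc12 | intermediate
16 | 2,2-dimethyl-3,4-dihydro-2H-chromene-5,8-dione | O=C1C=CC(=O)C2=C1CCC(C)(C)O2 | intermediate
17 | hydroquinone adduct, formed in the flask and not isolated: compound 11 carrying a 5,8-dihydroxy-2,2-dimethyl-3,4-dihydro-2H-chromen-6-yl group on C3 | O=c1c(-c2cc(O)c3OC(C)(C)CCc3c2O)c(N2CCOCC2)oc2c(CC=C(C)C)c(OCOC)c3CCC(C)(C)Oc3c12 | intermediate
18 | 7-O-methoxymethyl ether of the target: coumaronochromone (benzofuro[2,3-b]chromen-4-one) with 7-OMOM, 8-prenyl, 5'-OH and 2,2-dimethyldihydropyran rings fused at C5–C6 (O on C5) and C3'–C4' (O on C4') | O=c1c2c3cc(O)c4OC(C)(C)CCc4c3oc2oc2c(CC=C(C)C)c(OCOC)c3CCC(C)(C)Oc3c12 | intermediate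
19 | CNP0081329.0: 7,5'-dihydroxy-8-(3-methylbut-2-en-1-yl)coumaronochromone with 2,2-dimethyldihydropyran rings fused at C5–C6 (O on C5) and C3'–C4' (O on C4') | O=c1c2c3cc(O)c4OC(C)(C)CCc4c3oc2oc2c(CC=C(C)C)c(O)c3CCC(C)(C)Oc3c12 | target

Total step count: 11. Longest linear sequence: 8 steps (steps 1–6, 10, 11); the quinone branch (steps 7–9) joins at step 10.

Steps most likely to fail

Step 10. C-alkylation of the deactivated alkoxyquinone by the aminochromone may be slower than redox side reactions. In particular, unreacted 16 may oxidise adduct 17 to an arylquinone that cannot cyclise, or some attack may occur at C7 of the quinone and lead to the isomeric furan. The fallback sets out from 8 and comes back to the route at 19. Ketone 8 is heated with DMF dimethyl acetal to the open-chain enaminone F1, the classical Nenitzescu substrate. F1 is condensed with 16 in AcOH, with loss of dimethylamine, to the 3-aroylbenzofuran-5-ol F2. The unhindered benzofuranol OH is acetylated (Ac2O, pyridine, 0 °C) to the monoacetate F3. DDQ in dioxane at room temperature should then close the pyranone ring by oxa-Michael addition of the chelated phenol to C2 of the benzofuran and dehydrogenation of the acetal C–H (the 2'-hydroxychalcone-to-flavone type of oxidative cyclisation), giving the coumaronochromone acetate F4. HCl in MeOH removes the acetate and the MOM group and gives 19.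

Step 4. Quinone methide 7 may be consumed by the prenyl alkene of a second molecule or by self-oligomerisation faster than by the unactivated alkene. The fallback sets out from 1 and comes back at 8; it performs the annulation before the prenyl group is present. Compound 1 is protected at the para-OH (MOMCl, i-Pr2NEt) to the MOM ether F5 and converted with one equivalent of CH2O/Me2NH into the mono-Mannich base F6. Heating F6 with isobutene gives the prenyl-free chroman ketone F7. The remaining phenol is alkylated with 3-chloro-3-methylbut-1-yne (K2CO3, KI, cat. CuI, acetone) to the propargyl ether F8, which is semi-hydrogenated (H2, Lindlar catalyst, quinoline) to the 1,1-dimethylallyl ether F9. Heating F9 (PhNEt2, 130 °C) should bring about an aromatic Claisen rearrangement that can only go to the one free ortho carbon and gives 8.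

Step 8. The electron-rich quinone methide 14 has no acyl stabilisation and may oligomerise before it meets isobutene; in addition, part of the aminomethylation in step 7 may go para to the phenol. The fallback sets out from 12 and comes back at 15, bypassing both steps. Phenol 12 is alkylated with 3-chloro-3-methylbut-1-yne (K2CO3, KI, cat. CuI, acetone) to the aryl propargyl ether F10. Heating F10 (PhNEt2, 180 °C) should give the 2H-chromene F11 by propargyl Claisen rearrangement, 1,5-hydrogen shift and 6π-electrocyclisation at the only free ortho position. Hydrogenation (H2, Pd/C, EtOAc) gives 15.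

Further compounds
F1 | step 10 | (E)-3-(dimethylamino)-1-[7-hydroxy-5-(methoxymethoxy)-2,2-dimethyl-6-(3-methylbut-2-en-1-yl)-3,4-dihydro-2H-chromen-8-yl]prop-2-en-1-one | CN(C)/C=C/C(=O)c1c(O)c(CC=C(C)C)c(OCOC)c2CCC(C)(C)Oc12
F2 | step 10 | 3-aroylbenzofuran-5-ol: benzofuran with a 2,2-dimethyldihydropyran fused at C6–C7 (O on C6), 5-OH, and the 7-hydroxy-5-(methoxymethoxy)-2,2-dimethyl-6-prenylchroman-8-yl carbonyl group on C3 | O=C(c1coc2c1cc(O)c1OC(C)(C)CCc12)c1c(O)c(CC=C(C)C)c(OCOC)c2CCC(C)(C)Oc12
F3 | step 10 | 5-O-acetate of F2 | CC(=O)Oc1cc2c(C(=O)c3c(O)c(CC=C(C)C)c(OCOC)c4CCC(C)(C)Oc34)coc2c2CCC(C)(C)Oc12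
F4 | step 10 | 5'-O-acetyl-7-O-methoxymethyl derivative of the target coumaronochromone | O=c1c2c3cc(OC(C)=O)c4OC(C)(C)CCc4c3oc2oc2c(CC=C(C)C)c(OCOC)c3CCC(C)(C)Oc3c12
F5 | step 4 | 1-[2,6-dihydroxy-4-(methoxymethoxy)phenyl]ethan-1-one | CC(=O)c1c(O)cc(OCOC)cc1O
F6 | step 4 | 1-[3-[(dimethylamino)methyl]-2,6-dihydroxy-4-(methoxymethoxy)phenyl]ethan-1-one | CC(=O)c1c(O)cc(OCOC)c(CN(C)C)c1O
F7 | step 4 | 1-[7-hydroxy-5-(methoxymethoxy)-2,2-dimethyl-3,4-dihydro-2H-chromen-8-yl]ethan-1-one | CC(=O)c1c(O)cc(OCOC)c2CCC(C)(C)Oc12
F8 | step 4 | 1-[5-(methoxymethoxy)-2,2-dimethyl-7-[(2-methylbut-3-yn-2-yl)oxy]-3,4-dihydro-2H-chromen-8-yl]ethan-1-one | CC(=O)c1c(OC(C)(C)C#C)cc(OCOC)c2CCC(C)(C)Oc12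
F9 | step 4 | 1-[5-(methoxymethoxy)-2,2-dimethyl-7-[(2-methylbut-3-en-2-yl)oxy]-3,4-dihydro-2H-chromen-8-yl]ethan-1-one | CC(=O)c1c(OC(C)(C)C=C)cc(OCOC)c2CCC(C)(C)Oc12
F10 | step 8 | 1,4-dimethoxy-2-[(2-methylbut-3-yn-2-yl)oxy]benzene | COc1ccc(OC)c(OC(C)(C)C#C)c1
F11 | step 8 | 5,8-dimethoxy-2,2-dimethyl-2H-chromene | COc1ccc(OC)c2OC(C)(C)C=Cc12
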